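**Retrosynthetic overview**
1. Target 23 comes from 22 by hydrolysis of an S-methyl vinylogous thioester and a silyl ether; ring C (the bridging six-membered ring of the bicyclo[3.2.1]octane) is closed last by an intramolecular Michael addition–elimination of a ring A ketone enolate onto an acyl ketene dithioacetal (20).
2. 20 comes from the cis-diquinane enone 18 by C-acylation with an isobutyryl donor and CS2/MeI; the angular acetyl of 18 is put on before ring B is closed by intramolecular C-alkylation.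
3. The monocyclic enone 16 is the union of fragment A (alkene 5) and fragment B (enone acetate 9) by a hydrogen-atom-transfer Giese addition, steered by the acetoxy group, followed by loss of acetic acid.
4. Fragment A comes from prenol (Sharpless epoxidation, cuprate opening); fragment B (ring A) comes from furfural (Piancatelli rearrangement, lipase resolution); the two acyl donors are N-acylbenzotriazoles.
5. Ring order: A (cyclopentenone) → B (cis-fused cyclopentane) → C (bridged ring).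

Assumption: the lipase acetylates the (4R)-enantiomer of 8, as it does 4-hydroxycyclopent-2-en-1-one itself; if the sense were reversed, the recovered alcohol would be acetylated with Ac2O instead.

**Fragment A**

Step 1
Reactants: 1 3-methylbut-2-en-1-ol
Product: 2 [(2S)-3,3-dimethyloxiran-2-yl]methanol
Conditions: Ti(OiPr)4 (5 mol%), L-(+)-diethyl tartrate (6 mol%), t-BuOOH, 4 Å MS, CH2Cl2, −20 °C
Reagents that add atoms: tert-butyl hydroperoxide, CC(C)(C)OO
Why: Sharpless asymmetric epoxidation, in which the L-(+)-tartrate titanium catalyst delivers oxygen to one face of the allylic alcohol and sets the (S) epoxide carbon.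

Step 2
Reactants: 2 [(2S)-3,3-dimethyloxiran-2-yl]methanol
Product: 3 (2R)-3-methyl-2-(prop-1-en-2-yl)butane-1,3-diol
Conditions: CH2=C(CH3)MgBr (3 eq), CuI (10 mol%), THF, −30 → 0 °C
Reagents that add atoms: isopropenylmagnesium bromide, CC(=C)[Mg]Br
Why: Copper-catalysed SN2 opening of the 2,3-epoxy alcohol at C2 (C3 is fully substituted) proceeds with inversion and gives the (R) stereocentre that becomes C3 of the target.

Step 3
Reactants: 3 (2R)-3-methyl-2-(prop-1-en-2-yl)butane-1,3-diol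
Product: 4 (2R)-3-hydroxy-3-methyl-2-(prop-1-en-2-yl)butyl methanesulfonate
Conditions: MsCl (1.05 eq), Et3N, CH2Cl2, −20 °C
Reagents that add atoms: methanesulfonyl chloride, CS(Cl)(=O)=O
Why: Selective sulfonylation of the primary hydroxyl beside the hindered tertiary one; the stereocentre is untouched.

Step 4
Reactants: 4 (2R)-3-hydroxy-3-methyl-2-(prop-1-en-2-yl)butyl methanesulfonate
Product: 5 (2R)-3-methyl-2-(prop-1-en-2-yl)-3-[(triethylsilyl)oxy]butyl methanesulfonate
Conditions: TESOTf, 2,6-lutidine, CH2Cl2, −78 → 0 °C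
Reagents that add atoms: triethylsilyl trifluoromethanesulfonate, CC[Si](CC)(CC)OS(=O)(=O)C(F)(F)F
Why: Silylation of the tertiary alcohol with a silyl triflate blocks oxetane formation and alkoxide chemistry in the later base steps.

**Fragment B**

Step 5
Reactants: 6 furan-2-carbaldehyde
Product: 7 rac-1-(furan-2-yl)ethan-1-ol
Conditions: MeMgBr, THF, 0 °C
Reagents that add atoms: methylmagnesium bromide, C[Mg]Br
Why: Grignard addition to the aldehyde gives the furyl carbinol needed for the rearrangement; its stereocentre is lost in the next step.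

Step 6
Reactants: 7 rac-1-(furan-2-yl)ethan-1-ol
Product: 8 rac-(4R,5S)-4-hydroxy-5-methylcyclopent-2-en-1-one
Conditions: ZnCl2, H2O/acetone (pH about 6), 60 °C
Reagents that add atoms: water, O
Why: Piancatelli rearrangement, whose conrotatory 4π electrocyclisation of the hydroxypentadienyl cation gives the trans 4-hydroxy-5-methyl enone as a racemate.

Step 7
Reactants: 8 rac-(4R,5S)-4-hydroxy-5-methylcyclopent-2-en-1-one
Product: 9 (1R,5S)-5-methyl-4-oxocyclopent-2-en-1-yl acetate
Conditions: lipase PS (Burkholderia cepacia), vinyl acetate, MTBE, 30 °C, to about 50% conversion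
Reagents that add atoms: vinyl acetate, CC(=O)OC=C
Why: Enzymatic kinetic resolution by transesterification acetylates only the (4R,5S)-alcohol, and the unreacted (4S,5R)-alcohol is removed by chromatography.

**Acyl donors**

Step 8
Reactants: 10 1H-benzotriazole; 11 acetyl chloride
Product: 12 1-(1H-benzotriazol-1-yl)ethan-1-one
Conditions: Et3N, CH2Cl2, 0 °C → rt
Reagents that add atoms: none
Why: N-acylation of benzotriazole gives a neutral acyl donor that C-acylates magnesium enolates without O-acylation.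

Step 9
Reactants: 10 1H-benzotriazole; 13 2-methylpropanoyl chloride
Product: 14 1-(1H-benzotriazol-1-yl)-2-methylpropan-1-one
Conditions: Et3N, CH2Cl2, 0 °C → rt
Reagents that add atoms: none
Why: N-acylation of benzotriazole, as in step 8, gives the isobutyryl donor.

**Union and ring construction**

Step 10
Reactants: 5 (2R)-3-methyl-2-(prop-1-en-2-yl)-3-[(triethylsilyl)oxy]butyl methanesulfonate; 9 (1R,5S)-5-methyl-4-oxocyclopent-2-en-1-yl acetate (1.5 eq)
Product: 16 (4S)-4-{(3R)-3-[(methanesulfonyloxy)methyl]-2,4-dimethyl-4-[(triethylsilyl)oxy]pentan-2-yl}-2-methylcyclopent-2-en-1-one, via acetoxy ketone 15 (not isolated)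
Conditions: Fe(acac)3 (30 mol%), PhSiH3 (2.5 eq), EtOH/(CH2OH)2, 60 °C; then DBU, CH2Cl2, rt
Reagents that add atoms: none
Why: Iron-hydride hydrogen-atom transfer to the isopropenyl group gives a tertiary radical that undergoes Giese addition to the enone on the face anti to the neighbouring acetoxy group, which sets the ring stereocentre and the quaternary carbon, and DBU then expels acetate (E1cB) to give the 2-methylcyclopentenone.

Step 11
Reactants: 16 (4S)-4-{(3R)-3-[(methanesulfonyloxy)methyl]-2,4-dimethyl-4-[(triethylsilyl)oxy]pentan-2-yl}-2-methylcyclopent-2-en-1-one; 12 1-(1H-benzotriazol-1-yl)ethan-1-one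
Product: 17 (4R)-5-acetyl-4-{(3R)-3-[(methanesulfonyloxy)methyl]-2,4-dimethyl-4-[(triethylsilyl)oxy]pentan-2-yl}-2-methylcyclopent-2-en-1-one
Conditions: MgBr2·OEt2 (2.5 eq), iPr2NEt (3 eq), CH2Cl2, rt
Reagents that add atoms: none
Why: Claisen-type C-acylation under soft enolisation occurs at the only enolisable α-carbon (the ring CH2) and is driven by the magnesium chelate of the β-diketone; the new centre is epimerisable and irrelevant.

Step 12
Reactants: 17 (4R)-5-acetyl-4-{(3R)-3-[(methanesulfonyloxy)methyl]-2,4-dimethyl-4-[(triethylsilyl)oxy]pentan-2-yl}-2-methylcyclopent-2-en-1-one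
Product: 18 (1R,5S,7S)-1-acetyl-3,6,6-trimethyl-7-{2-[(triethylsilyl)oxy]propan-2-yl}bicyclo[3.3.0]oct-3-en-2-one
Conditions: Cs2CO3, NaI (cat.), DMF, 50 °C
Reagents that add atoms: none
Why: Intramolecular C-alkylation (5-exo-tet, iodide formed in situ) of the β-diketone enolate closes ring B, which can only be cis-fused, so the existing ring stereocentre sets the angular quaternary centre with the acetyl group on the convex face.

Step 13
Reactants: 18 (1R,5S,7S)-1-acetyl-3,6,6-trimethyl-7-{2-[(triethylsilyl)oxy]propan-2-yl}bicyclo[3.3.0]oct-3-en-2-one; 14 1-(1H-benzotriazol-1-yl)-2-methylpropan-1-one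
Product: 20 (1S,5S,7S)-1-{2-[bis(methylsulfanyl)methylidene]-4-methyl-3-oxopentanoyl}-3,6,6-trimethyl-7-{2-[(triethylsilyl)oxy]propan-2-yl}bicyclo[3.3.0]oct-3-en-2-one, via triketone 19 (not isolated)
Conditions: MgBr2·OEt2, iPr2NEt, CH2Cl2, rt; solvent switch to DMF; K2CO3, CS2, 0 °C; then MeI, rt
Reagents that add atoms: carbon disulfide, S=C=S; iodomethane, CI
Why: Claisen-type C-acylation of the acetyl methyl (the only enolisable position) gives the β-diketone, whose central carbon is dithiocarboxylated and doubly S-methylated to the α-oxo ketene dithioacetal; no stereocentre changes.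

Step 14
Reactants: 20 (1S,5S,7S)-1-{2-[bis(methylsulfanyl)methylidene]-4-methyl-3-oxopentanoyl}-3,6,6-trimethyl-7-{2-[(triethylsilyl)oxy]propan-2-yl}bicyclo[3.3.0]oct-3-en-2-one
Product: 22 (1S,3S,5S,7R)-4,4,7-trimethyl-9-(2-methylpropanoyl)-8-(methylsulfanyl)-3-{2-[(triethylsilyl)oxy]propan-2-yl}tricyclo[5.3.1.0^1,5]undec-8-ene-10,11-dione, via copper enolate 21 (not isolated)
Conditions: [(Ph3P)CuH]6 (0.4 eq), toluene/THF, −40 °C → rt
Reagents that add atoms: none
Why: Conjugate reduction of the ring enone by the copper hydride gives the ring-ketone enolate regiospecifically, and its intramolecular Michael addition–elimination (6-endo-trig) onto the ketene dithioacetal closes ring C; the acceptor is held on the convex face by the angular carbon, so the new quaternary centre forms with its methyl on the ring B side.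

Step 15
Reactants: 22 (1S,3S,5S,7R)-4,4,7-trimethyl-9-(2-methylpropanoyl)-8-(methylsulfanyl)-3-{2-[(triethylsilyl)oxy]propan-2-yl}tricyclo[5.3.1.0^1,5]undec-8-ene-10,11-dione
Product: 23 (1S,3S,5S,7S)-8-hydroxy-3-(2-hydroxypropan-2-yl)-4,4,7-trimethyl-9-(2-methylpropanoyl)tricyclo[5.3.1.0^1,5]undec-8-ene-10,11-dione
Conditions: 1 M HCl, THF/H2O, 40 °C
Reagents that add atoms: water, O
Why: Acid hydrolysis (addition–elimination of water) converts the doubly activated vinylogous thioester into the enolised β-triketone and also cleaves the triethylsilyl ether; no stereocentre is touched.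

**Compound list**
1 | 3-methylbut-2-en-1-ol | CC(C)=CCO | starting material
2 | [(2S)-3,3-dimethyloxiran-2-yl]methanol | OC[C@@H]1OC1(C)C | intermediate
3 | (2R)-3-methyl-2-(prop-1-en-2-yl)butane-1,3-diol | CC(=C)[C@@H](C(C)(C)O)CO | intermediate
4 | (2R)-3-hydroxy-3-methyl-2-(prop-1-en-2-yl)butyl methanesulfonate | CC(=C)[C@@H](C(C)(C)O)COS(C)(=O)=O | intermediate
5 | (2R)-3-methyl-2-(prop-1-en-2-yl)-3-[(triethylsilyl)oxy]butyl methanesulfonate (fragment A) | CC(=C)[C@@H](C(C)(C)O[Si](CC)(CC)CC)COS(C)(=O)=O | intermediate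
6 | furan-2-carbaldehyde | O=Cc1ccco1 | starting material
7 | rac-1-(furan-2-yl)ethan-1-ol | CC(O)c1ccco1 | intermediate
8 | rac-(4R,5S)-4-hydroxy-5-methylcyclopent-2-en-1-one (trans racemate, one enantiomer drawn) | C[C@H]1[C@H](O)C=CC1=O | intermediate
9 | (1R,5S)-5-methyl-4-oxocyclopent-2-en-1-yl acetate (fragment B) | C[C@H]1[C@H](OC(C)=O)C=CC1=O | intermediate
10 | 1H-benzotriazole | c1ccc2[nH]nnc2c1 | starting material
11 | acetyl chloride | CC(Cl)=O | starting material
12 | 1-(1H-benzotriazol-1-yl)ethan-1-one | CC(=O)n1nnc2ccccc12 | intermediate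
13 | 2-methylpropanoyl chloride | CC(C)C(Cl)=O | starting material
14 | 1-(1H-benzotriazol-1-yl)-2-methylpropan-1-one | CC(C)C(=O)n1nnc2ccccc12 | intermediate
15 | (1R,2S,5R)-5-{(3R)-3-[(methanesulfonyloxy)methyl]-2,4-dimethyl-4-[(triethylsilyl)oxy]pentan-2-yl}-2-methyl-3-oxocyclopentyl acetate (not isolated) | C[C@H]1[C@H](OC(C)=O)[C@H](CC1=O)C(C)(C)[C@H](COS(C)(=O)=O)C(C)(C)O[Si](CC)(CC)CC | intermediate
16 | (4S)-4-{(3R)-3-[(methanesulfonyloxy)methyl]-2,4-dimethyl-4-[(triethylsilyl)oxy]pentan-2-yl}-2-methylcyclopent-2-en-1-one | CC1=C[C@H](CC1=O)C(C)(C)[C@H](COS(C)(=O)=O)C(C)(C)O[Si](CC)(CC)CC | intermediate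
17 | (4R)-5-acetyl-4-{(3R)-3-[(methanesulfonyloxy)methyl]-2,4-dimethyl-4-[(triethylsilyl)oxy]pentan-2-yl}-2-methylcyclopent-2-en-1-one (C5 epimers, largely enolised) | CC1=C[C@H](C(C(C)=O)C1=O)C(C)(C)[C@H](COS(C)(=O)=O)C(C)(C)O[Si](CC)(CC)CC | intermediate
18 | (1R,5S,7S)-1-acetyl-3,6,6-trimethyl-7-{2-[(triethylsilyl)oxy]propan-2-yl}bicyclo[3.3.0]oct-3-en-2-one (cis-fused) | CC1=C[C@H]2C(C)(C)[C@@H](C(C)(C)O[Si](CC)(CC)CC)C[C@@]2(C(C)=O)C1=O | intermediate
19 | (1R,5S,7S)-3,6,6-trimethyl-1-(4-methyl-3-oxopentanoyl)-7-{2-[(triethylsilyl)oxy]propan-2-yl}bicyclo[3.3.0]oct-3-en-2-one (not isolated) | CC1=C[C@H]2C(C)(C)[C@@H](C(C)(C)O[Si](CC)(CC)CC)C[C@@]2(C(=O)CC(=O)C(C)C)C1=O | intermediate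
20 | (1S,5S,7S)-1-{2-[bis(methylsulfanyl)methylidene]-4-methyl-3-oxopentanoyl}-3,6,6-trimethyl-7-{2-[(triethylsilyl)oxy]propan-2-yl}bicyclo[3.3.0]oct-3-en-2-one | CC1=C[C@H]2C(C)(C)[C@@H](C(C)(C)O[Si](CC)(CC)CC)C[C@@]2(C(=O)C(C(=O)C(C)C)=C(SC)SC)C1=O | intermediate
21 | copper enolate of the ring ketone of 3,4-dihydro-20 (enolate double bond C2=C3; not isolated) | CC1=C(O[Cu])[C@]2(C(=O)C(C(=O)C(C)C)=C(SC)SC)C[C@H](C(C)(C)O[Si](CC)(CC)CC)C(C)(C)[C@@H]2C1 | intermediate
22 | (1S,3S,5S,7R)-4,4,7-trimethyl-9-(2-methylpropanoyl)-8-(methylsulfanyl)-3-{2-[(triethylsilyl)oxy]propan-2-yl}tricyclo[5.3.1.0^1,5]undec-8-ene-10,11-dione | CC(C)C(=O)C1=C(SC)[C@]2(C)C[C@H]3C(C)(C)[C@@H](C(C)(C)O[Si](CC)(CC)CC)C[C@@]3(C1=O)C2=O | intermediate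
23 | (1S,3S,5S,7S)-8-hydroxy-3-(2-hydroxypropan-2-yl)-4,4,7-trimethyl-9-(2-methylpropanoyl)tricyclo[5.3.1.0^1,5]undec-8-ene-10,11-dione | CC(C)C(=O)C1=C(O)[C@]2(C)C[C@H]3C(C)(C)[C@@H](C(C)(C)O)C[C@@]3(C1=O)C2=O | target

**Step count**
Total steps: 15. Longest linear sequence: 10 (steps 1–4, then 10–15). Fragment B (steps 5–7) and the two acyl donors (steps 8 and 9) are made in parallel.

**Steps most likely to fail, with fallbacks**

Step 10 (radical union of the two hindered fragments). The fallback sets out from 5 and comes back at 15. The tertiary radical is made by photoredox decarboxylation of an oxalate instead of by hydrogen-atom transfer. Mukaiyama hydration of 5 (Mn(dpm)3, PhSiH3, O2, iPrOH) gives the tertiary alcohol (2S)-2-(2-hydroxypropan-2-yl)-3-methyl-3-[(triethylsilyl)oxy]butyl methanesulfonate F1. Acylation with ClC(=O)CO2Me, Et3N and DMAP gives methyl (3S)-3-[(methanesulfonyloxy)methyl]-2,4-dimethyl-4-[(triethylsilyl)oxy]pentan-2-yl oxalate F2. One equivalent of aqueous CsOH gives cesium 2-({(3S)-3-[(methanesulfonyloxy)methyl]-2,4-dimethyl-4-[(triethylsilyl)oxy]pentan-2-yl}oxy)-2-oxoacetate F3. Irradiation (blue LED) of F3 and 9 with Ir[dF(CF3)ppy]2(dtbbpy)PF6 in DME/DMF/H2O gives 15, which is treated with DBU as in step 10.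

Step 12 (quaternary centre by alkylation with a hindered, β-branched electrophile). The fallback sets out from 16 and comes back at 18; the ring is closed before the acetyl group is introduced. NaI in acetone gives (4S)-4-{(3S)-3-(iodomethyl)-2,4-dimethyl-4-[(triethylsilyl)oxy]pentan-2-yl}-2-methylcyclopent-2-en-1-one F4. LiN(iPr)2 in THF (−78 °C → rt) forms the kinetic, more reactive ketone enolate at the ring CH2, which cyclises to (1R,5R,7S)-3,6,6-trimethyl-7-{2-[(triethylsilyl)oxy]propan-2-yl}bicyclo[3.3.0]oct-3-en-2-one F5. A second deprotonation with LiN(iPr)2 at the ring-fusion carbon and C-acylation with 12 on the convex face gives 18.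

Step 14 (the copper hydride may also attack the ketene dithioacetal, or the enolate may not cyclise). The fallback sets out from 18 and comes back at 22; the ring alkene is removed before the acceptor is built and the enolate is made with base. Hydrogenation (H2, Pd/C, EtOAc) gives (1R,5S,7S)-1-acetyl-3,6,6-trimethyl-7-{2-[(triethylsilyl)oxy]propan-2-yl}bicyclo[3.3.0]octan-2-one F6. Acylation with 14 (MgBr2·OEt2, iPr2NEt) gives (1R,5S,7S)-3,6,6-trimethyl-1-(4-methyl-3-oxopentanoyl)-7-{2-[(triethylsilyl)oxy]propan-2-yl}bicyclo[3.3.0]octan-2-one F7. K2CO3, CS2 and MeI give (1S,5S,7S)-1-{2-[bis(methylsulfanyl)methylidene]-4-methyl-3-oxopentanoyl}-3,6,6-trimethyl-7-{2-[(triethylsilyl)oxy]propan-2-yl}bicyclo[3.3.0]octan-2-one F8. KOtBu in THF at −20 °C deprotonates the only remaining acidic position (the ring α-carbon bearing the methyl), and the same Michael addition–elimination gives 22.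

**Further compounds**
F1 | step 10 | (2S)-2-(2-hydroxypropan-2-yl)-3-methyl-3-[(triethylsilyl)oxy]butyl methanesulfonate | CC(C)(O)[C@H](COS(C)(=O)=O)C(C)(C)O[Si](CC)(CC)CC
F2 | step 10 | methyl (3S)-3-[(methanesulfonyloxy)methyl]-2,4-dimethyl-4-[(triethylsilyl)oxy]pentan-2-yl oxalate | COC(=O)C(=O)OC(C)(C)[C@H](COS(C)(=O)=O)C(C)(C)O[Si](CC)(CC)CC
F3 | step 10 | cesium 2-({(3S)-3-[(methanesulfonyloxy)methyl]-2,4-dimethyl-4-[(triethylsilyl)oxy]pentan-2-yl}oxy)-2-oxoacetate | [Cs+].[O-]C(=O)C(=O)OC(C)(C)[C@H](COS(C)(=O)=O)C(C)(C)O[Si](CC)(CC)CC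
F4 | step 12 | (4S)-4-{(3S)-3-(iodomethyl)-2,4-dimethyl-4-[(triethylsilyl)oxy]pentan-2-yl}-2-methylcyclopent-2-en-1-one | CC1=C[C@H](CC1=O)C(C)(C)[C@H](CI)C(C)(C)O[Si](CC)(CC)CC
F5 | step 12 | (1R,5R,7S)-3,6,6-trimethyl-7-{2-[(triethylsilyl)oxy]propan-2-yl}bicyclo[3.3.0]oct-3-en-2-one (cis-fused) | CC1=C[C@H]2C(C)(C)[C@@H](C(C)(C)O[Si](CC)(CC)CC)C[C@H]2C1=O
F6 | step 14 | (1R,5S,7S)-1-acetyl-3,6,6-trimethyl-7-{2-[(triethylsilyl)oxy]propan-2-yl}bicyclo[3.3.0]octan-2-one (C3 epimers) | CC1C[C@H]2C(C)(C)[C@@H](C(C)(C)O[Si](CC)(CC)CC)C[C@@]2(C(C)=O)C1=O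
F7 | step 14 | (1R,5S,7S)-3,6,6-trimethyl-1-(4-methyl-3-oxopentanoyl)-7-{2-[(triethylsilyl)oxy]propan-2-yl}bicyclo[3.3.0]octan-2-one (C3 epimers) | CC1C[C@H]2C(C)(C)[C@@H](C(C)(C)O[Si](CC)(CC)CC)C[C@@]2(C(=O)CC(=O)C(C)C)C1=O
F8 | step 14 | (1S,5S,7S)-1-{2-[bis(methylsulfanyl)methylidene]-4-methyl-3-oxopentanoyl}-3,6,6-trimethyl-7-{2-[(triethylsilyl)oxy]propan-2-yl}bicyclo[3.3.0]octan-2-one (C3 epimers) | CC1C[C@H]2C(C)(C)[C@@H](C(C)(C)O[Si](CC)(CC)CC)C[C@@]2(C(=O)C(C(=O)C(C)C)=C(SC)SC)C1=O
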